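**Retrosynthetic overview**

- The target comes from global O-demethylation and desilylation of a hexamethyl ether, whose stilbene arm is attached last by Heck coupling at C6 of ring system 1.
- The furan ring of ring system 2 (O1'–C2' and C2'–C3') is closed by a [4+1] annulation of the ring B ortho-quinone methide with a chiral 4-methoxybenzylsulfonium ylide.
- Ring B (C3a', C4', C5', C6', C7', C7a') is a resorcinol with oxygens on C4' and C7a', C3' on C3a' between them and C3 of ring system 1 on C6' opposite. This 2,5-disubstituted resorcinol pattern is what a 3-substituted cyclobutenone (supplying C5', C6', C7', C7a') and a siloxyalkyne (supplying C3a', C4') give in a Danheiser benzannulation.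
- The cyclobutenone on C3 comes from a terminal alkyne and dichloroketene; the alkyne comes from a trans ester made by enantioselective dirhodium-carbene C–H insertion (C2–C3). The siloxyalkyne comes from 3,5-dimethoxybenzaldehyde.
- Order of ring formation: furan ring of ring system 1, then ring B, then furan ring of ring system 2.

Key step: step 14

Assumption on the starting material: 4-bromo-2-hydroxy-6-methoxybenzaldehyde is taken as a catalogue compound; it places the future C3a between the two ring A oxygens from the start, which substitution or metalation of 3-bromo-5-methoxyphenol would not do reliably.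

Assumption on absolute sense: the (R)-phthaloyl-tert-leucinate dirhodium catalyst is taken to give the 2S insertion product, and the ylide from (2S,5S)-2,5-dimethylthiolane to give 2'S; if either sense proved opposite, the antipodal catalyst or sulfide would be used with no other change.

Shorthand in names: R1 = (2S,3S)-6-bromo-4-methoxy-2-(4-methoxyphenyl)-2,3-dihydro-1-benzofuran-3-yl (trans); Ar = 3,5-dimethoxyphenyl; TBS = tert-butyldimethylsilyl; TIPS = triisopropylsilyl; PMB = 4-methoxybenzyl.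

**Route**

Step 1
Reactants: 1 4-bromo-2-hydroxy-6-methoxybenzaldehyde; 2 4-methoxybenzyl chloride
Product: 3 4-bromo-2-methoxy-6-[(4-methoxybenzyl)oxy]benzaldehyde
Conditions: K2CO3, DMF, 60 °C
Reagents that add atoms: none
Why: Williamson etherification of the salicylaldehyde hydroxyl with a reactive benzylic chloride should be clean, and it installs the O–CH2 group that later becomes C2 with its 4-methoxyphenyl substituent.

Step 2
Reactants: 3 4-bromo-2-methoxy-6-[(4-methoxybenzyl)oxy]benzaldehyde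
Product: 5 2-[4-bromo-2-methoxy-6-(4-methoxybenzyloxy)phenyl]acetonitrile, via N-(1-tosylvinyl)formamide 4 (not isolated)
Conditions: TosMIC, t-BuOK, DME, −40 °C; then MeOH, reflux
Reagents that add atoms: p-toluenesulfonylmethyl isocyanide (TosMIC), Cc1ccc(S(=O)(=O)C[N+]#[C-])cc1
Why: van Leusen reductive cyanation, in which the TosMIC anion adds to the aldehyde, the oxazoline opens to vinylformamide 4 and methanolysis removes formyl and sulfinate, should give the one-carbon homologue under basic conditions that spare the acid-labile PMB ether.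

Step 3
Reactants: 5 2-[4-bromo-2-methoxy-6-(4-methoxybenzyloxy)phenyl]acetonitrile
Product: 6 2-[4-bromo-2-methoxy-6-(4-methoxybenzyloxy)phenyl]acetic acid
Conditions: KOH, ethylene glycol–H2O, 120 °C; then aq. HCl to pH 3, 0 °C
Reagents that add atoms: water, O; potassium hydroxide, [K+].[OH-]
Why: alkaline hydrolysis of an arylacetonitrile through the amide is standard, and aryl bromide, methyl ether and PMB ether are stable to hot base.

Step 4
Reactants: 6 2-[4-bromo-2-methoxy-6-(4-methoxybenzyloxy)phenyl]acetic acid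
Product: 7 methyl 2-[4-bromo-2-methoxy-6-(4-methoxybenzyloxy)phenyl]acetate
Conditions: MeI, K2CO3, DMF, rt
Reagents that add atoms: iodomethane, CI
Why: O-alkylation of the carboxylate gives the methyl ester without acid, so the PMB ether is not put at risk.

Step 5
Reactants: 7 methyl 2-[4-bromo-2-methoxy-6-(4-methoxybenzyloxy)phenyl]acetate
Product: 8 methyl 2-[4-bromo-2-methoxy-6-(4-methoxybenzyloxy)phenyl]-2-diazoacetate
Conditions: p-ABSA, DBU, MeCN, 0 °C → rt
Reagents that add atoms: 4-acetamidobenzenesulfonyl azide (p-ABSA), CC(=O)Nc1ccc(S(=O)(=O)N=[N+]=[N-])cc1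
Why: Regitz diazo transfer to the arylacetate enolate should give the donor/acceptor diazo ester, though the two ortho alkoxy groups may slow enolisation and call for longer reaction time.

Step 6
Reactants: 8 methyl 2-[4-bromo-2-methoxy-6-(4-methoxybenzyloxy)phenyl]-2-diazoacetate
Product: 9 methyl (2S,3R)-6-bromo-4-methoxy-2-(4-methoxyphenyl)-2,3-dihydro-1-benzofuran-3-carboxylate (cis)
Conditions: Rh2(R-PTTL)4 [dirhodium tetrakis(N-phthaloyl-(R)-tert-leucinate)] (1 mol %), toluene, −60 °C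
Reagents that add atoms: none
Why: the chiral dirhodium carboxylate forms a donor/acceptor carbene that inserts into the activated benzylic ether C–H five atoms away (C2–C3, furan ring of ring system 1); the concerted insertion is cis-selective and the catalyst fixes C2 as S, while insertion into the methoxy C–H is much slower.

Step 7
Reactants: 9 methyl (2S,3R)-6-bromo-4-methoxy-2-(4-methoxyphenyl)-2,3-dihydro-1-benzofuran-3-carboxylate
Product: 10 methyl (2S,3S)-6-bromo-4-methoxy-2-(4-methoxyphenyl)-2,3-dihydro-1-benzofuran-3-carboxylate (trans)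
Conditions: NaOMe, MeOH, rt
Reagents that add atoms: none
Why: base-mediated epimerisation through the ester enolate should move C3 to the thermodynamically preferred trans arrangement while C2, which carries no acidic hydrogen, keeps its configuration.

Step 8
Reactants: 10 methyl (2S,3S)-6-bromo-4-methoxy-2-(4-methoxyphenyl)-2,3-dihydro-1-benzofuran-3-carboxylate
Product: 12 (2S,3S)-6-bromo-3-ethynyl-4-methoxy-2-(4-methoxyphenyl)-2,3-dihydro-1-benzofuran (trans), via aldehyde 11 (not isolated)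
Conditions: DIBAL-H, CH2Cl2, −78 °C; then MeOH, K2CO3, dimethyl (1-diazo-2-oxopropyl)phosphonate, −78 °C → rt
Reagents that add atoms: dimethyl (1-diazo-2-oxopropyl)phosphonate (Ohira–Bestmann reagent), CC(=O)C(=[N+]=[N-])P(=O)(OC)OC
Why: DIBAL-H at −78 °C stops at the aluminium hemiacetal, and methanol with carbonate releases aldehyde 11 in the presence of the diazomethylphosphonate anion for Ohira–Bestmann (Seyferth–Gilbert) homologation; any epimerisation of 11 at C3 converges on the trans isomer.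

Step 9
Reactants: 12 (2S,3S)-6-bromo-3-ethynyl-4-methoxy-2-(4-methoxyphenyl)-2,3-dihydro-1-benzofuran
Product: 13 3-[(2S,3R)-6-bromo-4-methoxy-2-(4-methoxyphenyl)-2,3-dihydro-1-benzofuran-3-yl]-4,4-dichlorocyclobut-2-en-1-one (trans; the 3R label is only a priority change caused by the CCl2 group)
Conditions: Cl3CCOCl, zinc–copper couple, Et2O–DME, rt → 40 °C
Reagents that add atoms: trichloroacetyl chloride, ClC(=O)C(Cl)(Cl)Cl
Why: dichloroketene made in situ by zinc dechlorination adds [2+2] to the terminal alkyne with the substituted alkyne carbon bonding to CCl2, the standard entry to 3-substituted cyclobutenones; DME ties up the zinc chloride.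

Step 10
Reactants: 13 3-[(2S,3R)-6-bromo-4-methoxy-2-(4-methoxyphenyl)-2,3-dihydro-1-benzofuran-3-yl]-4,4-dichlorocyclobut-2-en-1-one
Product: 14 3-R1-cyclobut-2-en-1-one (trans, 2S,3S)
Conditions: Zn dust, AcOH, TMEDA, EtOH, 0 °C
Reagents that add atoms: none
Why: buffered zinc reduction removes both α-chlorines of the dichloroketone at 0 °C, conditions under which the aryl bromide and the strained enone should survive.

Step 11
Reactants: 15 3,5-dimethoxybenzaldehyde; 16 ethynylmagnesium bromide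
Product: 17 1-(3,5-dimethoxyphenyl)prop-2-yn-1-ol (racemic)
Conditions: THF, 0 °C; then H2O/NH4Cl
Reagents that add atoms: none
Why: Grignard addition of the acetylide to an aromatic aldehyde is reliable; the carbinol centre need not be controlled because it becomes trigonal in step 19.

Step 12
Reactants: 17 1-(3,5-dimethoxyphenyl)prop-2-yn-1-ol
Product: 18 tert-butyl{[1-(3,5-dimethoxyphenyl)prop-2-yn-1-yl]oxy}dimethylsilane (racemic)
Conditions: TBSCl, imidazole, DMF, rt
Reagents that add atoms: tert-butyldimethylsilyl chloride, CC(C)(C)[Si](C)(C)Cl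
Why: standard silylation of a secondary propargylic alcohol.

Step 13
Reactants: 18 tert-butyl{[1-(3,5-dimethoxyphenyl)prop-2-yn-1-yl]oxy}dimethylsilane
Product: 21 3-(tert-butyldimethylsilyloxy)-3-(3,5-dimethoxyphenyl)-1-(triisopropylsilyloxy)prop-1-yne (racemic), via lithium acetylide 19 (not isolated), via lithium ynolate 20 (not isolated)
Conditions: n-BuLi, THF, −78 °C; add to LiOOt-Bu (from t-BuOOH and LiHMDS), −78 → 0 °C; then TIPSOTf, −78 °C
Reagents that add atoms: tert-butyl hydroperoxide, CC(C)(C)OO; triisopropylsilyl trifluoromethanesulfonate, CC(C)[Si](C(C)C)(C(C)C)OS(=O)(=O)C(F)(F)F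
Why: electrophilic oxygenation of the lithium acetylide by lithium tert-butyl peroxide gives the ynolate, which is O-silylated by the bulky silyl triflate to a siloxyalkyne stable enough to isolate; this avoids the enolisable α-aryl ester that an ester-homologation route would need.

Step 14
Reactants: 14 3-R1-cyclobut-2-en-1-one; 21 3-(tert-butyldimethylsilyloxy)-3-(3,5-dimethoxyphenyl)-1-(triisopropylsilyloxy)prop-1-yne
Product: 26 2-[(tert-butyldimethylsilyloxy)(3,5-dimethoxyphenyl)methyl]-5-R1-3-(triisopropylsilyloxy)phenol (two epimers at the carbinol carbon), via vinylketene 22 (not isolated), via 4-vinylcyclobutenone 23 (not isolated), via dienylketene 24 (not isolated), via cyclohexadienone 25 (not isolated)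
Conditions: 21 (1.3 equiv), toluene, 80 °C then 110 °C, sealed tube
Reagents that add atoms: none
Why: heat opens the cyclobutenone by 4π-electrocyclic cleavage of the C7'–C7a' bond to vinylketene 22, whose ketene adds [2+2] to the electron-rich siloxyalkyne (C7a'–C3a' and C5'–C4') to give 23, and a second 4π opening gives dienylketene 24. The closest known reaction type is the Danheiser benzannulation of 3-substituted cyclobutenones with trialkylsilyloxyalkynes to resorcinol monosilyl ethers. Ring B closes by thermal 6π-electrocyclisation of 24 (re-forming C7'–C7a') to dienone 25, which tautomerises to the phenol. The ring becomes aromatic, so no new stereocentre is made; the carbinol centre brought in with racemic 21 is erased in step 19. The selectivity needed is regiochemical: the ketene carbonyl carbon must bond to the oxygen-free alkyne carbon, which the polarisation of the ynol ether (nucleophilic β-carbon) secures, and this places the new hydroxyl next to the benzylic silyl ether. Only heat is used, with two strained four-membered rings spent on the way to an arene, so C2 and C3 of ring system 1 and the aryl bromide should be left alone; the slight excess of 21 limits acylation of the product phenol by 22.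

Step 15
Reactants: 26 2-[(tert-butyldimethylsilyloxy)(3,5-dimethoxyphenyl)methyl]-5-R1-3-(triisopropylsilyloxy)phenol
Product: 27 2-[(3,5-dimethoxyphenyl)(4-methylbenzenesulfonyl)methyl]-5-R1-3-(triisopropylsilyloxy)phenol (two epimers)
Conditions: p-TolSO2H (freshly liberated from its sodium salt), CH2Cl2, rt
Reagents that add atoms: 4-methylbenzenesulfinic acid, Cc1ccc(S(=O)O)cc1
Why: the benzylic silyl ether, activated by the ortho hydroxyl and ortho silyloxy groups, should ionise under the mild acidity of the sulfinic acid and be captured at sulfur to give the sulfone, while the aryl TIPS ether and the less easily ionised C2–O bond of ring system 1 should persist.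

Step 16
Reactants: 28 (2R,5R)-hexane-2,5-diol
Product: 29 (2R,5R)-hexane-2,5-diyl dimethanesulfonate
Conditions: MsCl, Et3N, CH2Cl2, 0 °C
Reagents that add atoms: methanesulfonyl chloride, CS(=O)(=O)Cl
Why: sulfonylation at oxygen leaves both stereocentres untouched.

Step 17
Reactants: 29 (2R,5R)-hexane-2,5-diyl dimethanesulfonate
Product: 30 (2S,5S)-2,5-dimethylthiolane
Conditions: Na2S·9H2O, DMSO, rt → 50 °C
Reagents that add atoms: sodium sulfide, [Na+].[Na+].[S-2]
Why: two successive SN2 displacements by sulfide, the second closing the five-membered ring, invert both centres and give the C2-symmetric trans thiolane.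

Step 18
Reactants: 30 (2S,5S)-2,5-dimethylthiolane; 2 4-methoxybenzyl chloride
Product: 31 (2S,5S)-1-(4-methoxybenzyl)-2,5-dimethylthiolan-1-ium tetrafluoroborate
Conditions: AgBF4, CH2Cl2, −20 °C → rt, dark
Reagents that add atoms: silver tetrafluoroborate, [Ag+].F[B-](F)(F)F
Why: S-alkylation of the sulfide is driven by precipitation of silver chloride and gives a salt with a non-nucleophilic counterion; because the sulfide is C2-symmetric, sulfur is not a stereocentre and a single salt results.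

Step 19
Reactants: 27 2-[(3,5-dimethoxyphenyl)(4-methylbenzenesulfonyl)methyl]-5-R1-3-(triisopropylsilyloxy)phenol; 31 (2S,5S)-1-(4-methoxybenzyl)-2,5-dimethylthiolan-1-ium tetrafluoroborate
Product: 33 (2S,3S)-6-bromo-3-[(2S,3S)-3-(3,5-dimethoxyphenyl)-2-(4-methoxyphenyl)-4-(triisopropylsilyloxy)-2,3-dihydro-1-benzofuran-6-yl]-4-methoxy-2-(4-methoxyphenyl)-2,3-dihydro-1-benzofuran (both rings trans), via ortho-quinone methide 32 (not isolated)
Conditions: Cs2CO3 (3 equiv), CH2Cl2, −20 °C → rt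
Reagents that add atoms: none
Why: Proposed new method: carbonate eliminates sulfinate from the phenoxide of 27 to give ortho-quinone methide 32 and deprotonates 31 to the semi-stabilised benzylic ylide; the ylide carbon adds to the exocyclic carbon (C2'–C3') to give a phenoxide betaine whose oxygen displaces the sulfide with inversion at C2' (O1'–C2', 5-exo-tet), the anti betaine closing fastest so that the ring is trans; the C2-symmetric thiolane exposes one face of the ylide and so fixes C2' as S, C3' following from the trans closure, while the remote centres of ring system 1 exert no control; the closest known reactions are the formal [4+1] annulations of ortho-quinone methides from 2-(sulfonylalkyl)phenols with carbonyl-stabilised sulfonium or ammonium ylides, chiral ones included, and the asymmetric epoxidation of aldehydes by chiral benzylsulfonium ylides.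

Step 20
Reactants: 33 (2S,3S)-6-bromo-3-[(2S,3S)-3-(3,5-dimethoxyphenyl)-2-(4-methoxyphenyl)-4-(triisopropylsilyloxy)-2,3-dihydro-1-benzofuran-6-yl]-4-methoxy-2-(4-methoxyphenyl)-2,3-dihydro-1-benzofuran; 34 4-methoxystyrene
Product: 35 (2S,3S)-3-[(2S,3S)-3-(3,5-dimethoxyphenyl)-2-(4-methoxyphenyl)-4-(triisopropylsilyloxy)-2,3-dihydro-1-benzofuran-6-yl]-4-methoxy-2-(4-methoxyphenyl)-6-[(E)-2-(4-methoxyphenyl)ethenyl]-2,3-dihydro-1-benzofuran
Conditions: Pd(OAc)2 (5 mol %), P(o-tol)3, Et3N, DMF, 100 °C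
Reagents that add atoms: none
Why: Heck coupling of the aryl bromide with the styrene proceeds by syn insertion and syn β-hydride elimination and should give the E-stilbene; the amine base leaves the stereocentres and the aryl silyl ether alone.

Step 21
Reactants: 35 (2S,3S)-3-[(2S,3S)-3-(3,5-dimethoxyphenyl)-2-(4-methoxyphenyl)-4-(triisopropylsilyloxy)-2,3-dihydro-1-benzofuran-6-yl]-4-methoxy-2-(4-methoxyphenyl)-6-[(E)-2-(4-methoxyphenyl)ethenyl]-2,3-dihydro-1-benzofuran
Product: 36 (2S,3S)-3-(3,5-dimethoxyphenyl)-6-{(2S,3S)-4-methoxy-2-(4-methoxyphenyl)-6-[(E)-2-(4-methoxyphenyl)ethenyl]-2,3-dihydro-1-benzofuran-3-yl}-2-(4-methoxyphenyl)-2,3-dihydro-1-benzofuran-4-ol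
Conditions: n-Bu4NF, THF, 0 °C; then H2O
Reagents that add atoms: none
Why: fluoride cleaves the aryl silyl ether rapidly and touches nothing else in the molecule.

Step 22
Reactants: 36 (2S,3S)-3-(3,5-dimethoxyphenyl)-6-{(2S,3S)-4-methoxy-2-(4-methoxyphenyl)-6-[(E)-2-(4-methoxyphenyl)ethenyl]-2,3-dihydro-1-benzofuran-3-yl}-2-(4-methoxyphenyl)-2,3-dihydro-1-benzofuran-4-ol
Product: 37 (2S,3S)-3-(3,5-dihydroxyphenyl)-6-{(2S,3S)-4-hydroxy-2-(4-hydroxyphenyl)-6-[(E)-2-(4-hydroxyphenyl)ethenyl]-2,3-dihydro-1-benzofuran-3-yl}-2-(4-hydroxyphenyl)-2,3-dihydro-1-benzofuran-4-ol (CNP0248228.2)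
Conditions: BCl3 (excess), n-Bu4NI, CH2Cl2, −78 → 0 °C; then ice-water
Reagents that add atoms: none
Why: boron trichloride complexes each aryl methyl ether and iodide removes the methyl group by SN2 at low temperature, a milder cleavage than boron tribromide at room temperature; should C2–O or C2'–O ionise, reclosure returns the thermodynamically preferred trans rings because C3 and C3' are untouched.

**Compound list**

1 | 4-bromo-2-hydroxy-6-methoxybenzaldehyde | O=Cc1c(O)cc(Br)cc1OC | starting material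
2 | 4-methoxybenzyl chloride | COc1ccc(CCl)cc1 | starting material
3 | 4-bromo-2-methoxy-6-[(4-methoxybenzyl)oxy]benzaldehyde | O=Cc1c(OC)cc(Br)cc1OCc1ccc(OC)cc1 | intermediate
4 | N-{2-[4-bromo-2-methoxy-6-(4-methoxybenzyloxy)phenyl]-1-tosylvinyl}formamide | O=CNC(=Cc1c(OC)cc(Br)cc1OCc1ccc(OC)cc1)S(=O)(=O)c1ccc(C)cc1 | intermediate
5 | 2-[4-bromo-2-methoxy-6-(4-methoxybenzyloxy)phenyl]acetonitrile | N#CCc1c(OC)cc(Br)cc1OCc1ccc(OC)cc1 | intermediate
6 | 2-[4-bromo-2-methoxy-6-(4-methoxybenzyloxy)phenyl]acetic acid | OC(=O)Cc1c(OC)cc(Br)cc1OCc1ccc(OC)cc1 | intermediate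
7 | methyl 2-[4-bromo-2-methoxy-6-(4-methoxybenzyloxy)phenyl]acetate | COC(=O)Cc1c(OC)cc(Br)cc1OCc1ccc(OC)cc1 | intermediate
8 | methyl 2-[4-bromo-2-methoxy-6-(4-methoxybenzyloxy)phenyl]-2-diazoacetate | COC(=O)C(=[N+]=[N-])c1c(OC)cc(Br)cc1OCc1ccc(OC)cc1 | intermediate
9 | methyl (2S,3R)-6-bromo-4-methoxy-2-(4-methoxyphenyl)-2,3-dihydro-1-benzofuran-3-carboxylate (cis) | Brc1cc(OC)c2c(c1)O[C@H](c1ccc(OC)cc1)[C@@H]2C(=O)OC | intermediate
10 | methyl (2S,3S)-6-bromo-4-methoxy-2-(4-methoxyphenyl)-2,3-dihydro-1-benzofuran-3-carboxylate (trans) | Brc1cc(OC)c2c(c1)O[C@H](c1ccc(OC)cc1)[C@H]2C(=O)OC | intermediate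
11 | (2S,3S)-6-bromo-4-methoxy-2-(4-methoxyphenyl)-2,3-dihydro-1-benzofuran-3-carbaldehyde | Brc1cc(OC)c2c(c1)O[C@H](c1ccc(OC)cc1)[C@H]2C=O | intermediate
12 | (2S,3S)-6-bromo-3-ethynyl-4-methoxy-2-(4-methoxyphenyl)-2,3-dihydro-1-benzofuran | Brc1cc(OC)c2c(c1)O[C@H](c1ccc(OC)cc1)[C@H]2C#C | intermediate
13 | 3-[(2S,3R)-6-bromo-4-methoxy-2-(4-methoxyphenyl)-2,3-dihydro-1-benzofuran-3-yl]-4,4-dichlorocyclobut-2-en-1-one | Brc1cc(OC)c2c(c1)O[C@H](c1ccc(OC)cc1)[C@H]2C1=CC(=O)C1(Cl)Cl | intermediate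
14 | 3-[(2S,3S)-6-bromo-4-methoxy-2-(4-methoxyphenyl)-2,3-dihydro-1-benzofuran-3-yl]cyclobut-2-en-1-one | Brc1cc(OC)c2c(c1)O[C@H](c1ccc(OC)cc1)[C@H]2C1=CC(=O)C1 | intermediate
15 | 3,5-dimethoxybenzaldehyde | COc1cc(OC)cc(C=O)c1 | starting material
16 | ethynylmagnesium bromide | C#C[Mg]Br | starting material
17 | 1-(3,5-dimethoxyphenyl)prop-2-yn-1-ol (racemic) | COc1cc(OC)cc(C(O)C#C)c1 | intermediate
18 | tert-butyl{[1-(3,5-dimethoxyphenyl)prop-2-yn-1-yl]oxy}dimethylsilane (racemic) | COc1cc(OC)cc(C(O[Si](C)(C)C(C)(C)C)C#C)c1 | intermediate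
19 | lithium acetylide of 18 | COc1cc(OC)cc(C(O[Si](C)(C)C(C)(C)C)C#C[Li])c1 | intermediate
20 | lithium 3-(tert-butyldimethylsilyloxy)-3-(3,5-dimethoxyphenyl)prop-1-yn-1-olate | [Li+].[O-]C#CC(O[Si](C)(C)C(C)(C)C)c1cc(OC)cc(OC)c1 | intermediate
21 | 3-(tert-butyldimethylsilyloxy)-3-(3,5-dimethoxyphenyl)-1-(triisopropylsilyloxy)prop-1-yne (racemic) | COc1cc(OC)cc(C(O[Si](C)(C)C(C)(C)C)C#CO[Si](C(C)C)(C(C)C)C(C)C)c1 | intermediate
22 | 3-R1-buta-1,3-dien-1-one (vinylketene) | Brc1cc(OC)c2c(c1)O[C@H](c1ccc(OC)cc1)[C@H]2C(=C)C=C=O | intermediate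
23 | 2-[(TBS-oxy)(Ar)methyl]-4-(1-R1-ethenyl)-3-(TIPS-oxy)cyclobut-2-en-1-one | Brc1cc(OC)c2c(c1)O[C@H](c1ccc(OC)cc1)[C@H]2C(=C)C1C(=O)C(C(O[Si](C)(C)C(C)(C)C)c2cc(OC)cc(OC)c2)=C1O[Si](C(C)C)(C(C)C)C(C)C | intermediate
24 | 2-[(TBS-oxy)(Ar)methyl]-5-R1-3-(TIPS-oxy)hexa-1,3,5-trien-1-one (dienylketene) | Brc1cc(OC)c2c(c1)O[C@H](c1ccc(OC)cc1)[C@H]2C(=C)C=C(O[Si](C(C)C)(C(C)C)C(C)C)C(=C=O)C(O[Si](C)(C)C(C)(C)C)c1cc(OC)cc(OC)c1 | intermediate
25 | 2-[(TBS-oxy)(Ar)methyl]-5-R1-3-(TIPS-oxy)cyclohexa-2,4-dien-1-one | Brc1cc(OC)c2c(c1)O[C@H](c1ccc(OC)cc1)[C@H]2C1=CC(O[Si](C(C)C)(C(C)C)C(C)C)=C(C(O[Si](C)(C)C(C)(C)C)c2cc(OC)cc(OC)c2)C(=O)C1 | intermediate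
26 | 2-[(tert-butyldimethylsilyloxy)(3,5-dimethoxyphenyl)methyl]-5-R1-3-(triisopropylsilyloxy)phenol | Brc1cc(OC)c2c(c1)O[C@H](c1ccc(OC)cc1)[C@H]2c1cc(O)c(C(O[Si](C)(C)C(C)(C)C)c2cc(OC)cc(OC)c2)c(O[Si](C(C)C)(C(C)C)C(C)C)c1 | intermediate
27 | 2-[(3,5-dimethoxyphenyl)(4-methylbenzenesulfonyl)methyl]-5-R1-3-(triisopropylsilyloxy)phenol | Brc1cc(OC)c2c(c1)O[C@H](c1ccc(OC)cc1)[C@H]2c1cc(O)c(C(c2cc(OC)cc(OC)c2)S(=O)(=O)c2ccc(C)cc2)c(O[Si](C(C)C)(C(C)C)C(C)C)c1 | intermediate
28 | (2R,5R)-hexane-2,5-diol | C[C@@H](O)CC[C@@H](C)O | starting material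
29 | (2R,5R)-hexane-2,5-diyl dimethanesulfonate | C[C@@H](OS(C)(=O)=O)CC[C@@H](C)OS(C)(=O)=O | intermediate
30 | (2S,5S)-2,5-dimethylthiolane | C[C@H]1CC[C@H](C)S1 | intermediate
31 | (2S,5S)-1-(4-methoxybenzyl)-2,5-dimethylthiolan-1-ium tetrafluoroborate | C[C@H]1CC[C@H](C)[S+]1Cc1ccc(OC)cc1.F[B-](F)(F)F | intermediate
32 | 6-[(3,5-dimethoxyphenyl)methylidene]-3-R1-5-(triisopropylsilyloxy)cyclohexa-2,4-dien-1-one (ortho-quinone methide) | Brc1cc(OC)c2c(c1)O[C@H](c1ccc(OC)cc1)[C@H]2C1=CC(=O)C(=Cc2cc(OC)cc(OC)c2)C(O[Si](C(C)C)(C(C)C)C(C)C)=C1 | intermediate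
33 | (2S,3S)-6-bromo-3-[(2S,3S)-3-(3,5-dimethoxyphenyl)-2-(4-methoxyphenyl)-4-(triisopropylsilyloxy)-2,3-dihydro-1-benzofuran-6-yl]-4-methoxy-2-(4-methoxyphenyl)-2,3-dihydro-1-benzofuran | Brc1cc(OC)c2c(c1)O[C@H](c1ccc(OC)cc1)[C@H]2c1cc(O[Si](C(C)C)(C(C)C)C(C)C)c2c(c1)O[C@H](c1ccc(OC)cc1)[C@H]2c1cc(OC)cc(OC)c1 | intermediate
34 | 4-methoxystyrene | C=Cc1ccc(OC)cc1 | starting material
35 | (2S,3S)-3-[(2S,3S)-3-(3,5-dimethoxyphenyl)-2-(4-methoxyphenyl)-4-(triisopropylsilyloxy)-2,3-dihydro-1-benzofuran-6-yl]-4-methoxy-2-(4-methoxyphenyl)-6-[(E)-2-(4-methoxyphenyl)ethenyl]-2,3-dihydro-1-benzofuran | COc1ccc(/C=C/c2cc(OC)c3c(c2)O[C@H](c2ccc(OC)cc2)[C@H]3c2cc(O[Si](C(C)C)(C(C)C)C(C)C)c3c(c2)O[C@H](c2ccc(OC)cc2)[C@H]3c2cc(OC)cc(OC)c2)cc1 | intermediate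
36 | (2S,3S)-3-(3,5-dimethoxyphenyl)-6-{(2S,3S)-4-methoxy-2-(4-methoxyphenyl)-6-[(E)-2-(4-methoxyphenyl)ethenyl]-2,3-dihydro-1-benzofuran-3-yl}-2-(4-methoxyphenyl)-2,3-dihydro-1-benzofuran-4-ol | COc1ccc(/C=C/c2cc(OC)c3c(c2)O[C@H](c2ccc(OC)cc2)[C@H]3c2cc(O)c3c(c2)O[C@H](c2ccc(OC)cc2)[C@H]3c2cc(OC)cc(OC)c2)cc1 | intermediate
37 | (2S,3S)-3-(3,5-dihydroxyphenyl)-6-{(2S,3S)-4-hydroxy-2-(4-hydroxyphenyl)-6-[(E)-2-(4-hydroxyphenyl)ethenyl]-2,3-dihydro-1-benzofuran-3-yl}-2-(4-hydroxyphenyl)-2,3-dihydro-1-benzofuran-4-ol (CNP0248228.2) | Oc1ccc(/C=C/c2cc(O)c3c(c2)O[C@H](c2ccc(O)cc2)[C@H]3c2cc(O)c3c(c2)O[C@H](c2ccc(O)cc2)[C@H]3c2cc(O)cc(O)c2)cc1 | target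

**Step count**

Total: 22 steps. Longest linear sequence: 16 steps (steps 1–10, 14, 15, 19, 20, 21, 22).

**Steps most likely to fail**

1. Step 19 (the [4+1] ring closure). The chiral sulfide is the only controlling element near C2' and C3', so the ylide may discriminate poorly between the two faces and give both trans diastereomers. The electron-rich sulfonium salt may also lose sulfide before it is deprotonated, and the quinone methide may oligomerise if the ylide is slow to form. The fallback uses known donor/donor carbene C–H insertion; it sets out from 26 and returns at 33. Compound 26 is O-alkylated with 2 (K2CO3, DMF) to the aryl 4-methoxybenzyl ether F1. HF·pyridine in THF removes the benzylic silyl group to give the diarylmethanol F2, Dess–Martin periodinane gives the diaryl ketone F3, and hydrazine hydrate with catalytic acetic acid in hot ethanol gives the hydrazone F4. MnO2 in CH2Cl2 oxidises F4 to the diaryldiazomethane F5. With enantiopure Rh2(PTAD)4 [dirhodium tetrakis(N-phthaloyl-1-adamantylglycinate)] at 0 °C, F5 should insert into the benzylic ether C–H to give the cis-2',3'-diaryl compound F6 with C3' set as S by the catalyst, whose handedness is selected for that configuration. Brief treatment with CF3CO2H in CH2Cl2 at 0 °C then equilibrates C2' through the 4-methoxybenzylic cation to the trans isomer, which is 33.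

2. Step 14 (the benzannulation). The alkyne carbon that must attack the ketene carries a branched, silyloxy-bearing substituent, so the [2+2] step may be slow. In that case the vinylketene would dimerise or acylate the product phenol, and prolonged heating could expel silanol from the product. The fallback sets out from 14 and returns at 27; the aryl carbinol is no longer carried through the pericyclic cascade but built afterwards. 3,3-Diethoxypropyne is converted by the protocol of step 13 into the smaller ketenophile 3,3-diethoxy-1-(triisopropylsilyloxy)prop-1-yne F7. Heating F7 with 14 as in step 14 should give the acetal phenol F8, and pyridinium p-toluenesulfonate in acetone–water unmasks the salicylaldehyde F9. 3,5-Dimethoxyphenylmagnesium bromide (2.2 equiv, THF, −78 → 0 °C) adds to give the ortho-hydroxy diarylmethanol F10, and 4-methylbenzenesulfinic acid in CH2Cl2 converts F10 into 27.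

3. Step 22 (global demethylation). Six aryl methyl ethers must be cleaved in the presence of an electron-rich stilbene and two benzylic C–O bonds. The Lewis acid may ionise these bonds or protonate the stilbene, leading to cation–olefin oligomerisation, and cleavage may stop at partly methylated stages. The fallback sets out from 33 and returns at 37; the ethers are removed before the stilbene exists, and the arm is brought in with an ester-protected styrene. Compound 33 is treated with n-Bu4NF and then BBr3 (CH2Cl2, −78 → 0 °C) to give the hexaphenol bromide F11. Ac2O with pyridine gives the hexaacetate F12. Heck coupling with 4-acetoxystyrene (Pd(OAc)2, P(o-tol)3, Et3N, DMF, 100 °C) gives the heptaacetate stilbene F13, and K2CO3 in MeOH at 0 °C under argon removes the acetates to give 37.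

Further compounds
F1 | step 19 | 4-methoxybenzyl ether of 26 | Brc1cc(OC)c2c(c1)O[C@H](c1ccc(OC)cc1)[C@H]2c1cc(OCc2ccc(OC)cc2)c(C(O[Si](C)(C)C(C)(C)C)c2cc(OC)cc(OC)c2)c(O[Si](C(C)C)(C(C)C)C(C)C)c1
F2 | step 19 | (3,5-dimethoxyphenyl)[2-(4-methoxybenzyloxy)-4-R1-6-(triisopropylsilyloxy)phenyl]methanol | Brc1cc(OC)c2c(c1)O[C@H](c1ccc(OC)cc1)[C@H]2c1cc(OCc2ccc(OC)cc2)c(C(O)c2cc(OC)cc(OC)c2)c(O[Si](C(C)C)(C(C)C)C(C)C)c1
F3 | step 19 | (3,5-dimethoxyphenyl)[2-(4-methoxybenzyloxy)-4-R1-6-(triisopropylsilyloxy)phenyl]methanone | Brc1cc(OC)c2c(c1)O[C@H](c1ccc(OC)cc1)[C@H]2c1cc(OCc2ccc(OC)cc2)c(C(=O)c2cc(OC)cc(OC)c2)c(O[Si](C(C)C)(C(C)C)C(C)C)c1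
F4 | step 19 | hydrazone of F3 | Brc1cc(OC)c2c(c1)O[C@H](c1ccc(OC)cc1)[C@H]2c1cc(OCc2ccc(OC)cc2)c(C(=NN)c2cc(OC)cc(OC)c2)c(O[Si](C(C)C)(C(C)C)C(C)C)c1
F5 | step 19 | diaryldiazomethane from F4 | Brc1cc(OC)c2c(c1)O[C@H](c1ccc(OC)cc1)[C@H]2c1cc(OCc2ccc(OC)cc2)c(C(=[N+]=[N-])c2cc(OC)cc(OC)c2)c(O[Si](C(C)C)(C(C)C)C(C)C)c1
F6 | step 19 | (2S,3S)-6-bromo-3-[(2R,3S)-3-(3,5-dimethoxyphenyl)-2-(4-methoxyphenyl)-4-(triisopropylsilyloxy)-2,3-dihydro-1-benzofuran-6-yl]-4-methoxy-2-(4-methoxyphenyl)-2,3-dihydro-1-benzofuran (second ring cis) | Brc1cc(OC)c2c(c1)O[C@H](c1ccc(OC)cc1)[C@H]2c1cc(O[Si](C(C)C)(C(C)C)C(C)C)c2c(c1)O[C@@H](c1ccc(OC)cc1)[C@H]2c1cc(OC)cc(OC)c1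
F7 | step 14 | 3,3-diethoxy-1-(triisopropylsilyloxy)prop-1-yne | CCOC(OCC)C#CO[Si](C(C)C)(C(C)C)C(C)C
F8 | step 14 | 2-(diethoxymethyl)-5-R1-3-(triisopropylsilyloxy)phenol | Brc1cc(OC)c2c(c1)O[C@H](c1ccc(OC)cc1)[C@H]2c1cc(O)c(C(OCC)OCC)c(O[Si](C(C)C)(C(C)C)C(C)C)c1
F9 | step 14 | 2-hydroxy-4-R1-6-(triisopropylsilyloxy)benzaldehyde | Brc1cc(OC)c2c(c1)O[C@H](c1ccc(OC)cc1)[C@H]2c1cc(O)c(C=O)c(O[Si](C(C)C)(C(C)C)C(C)C)c1
F10 | step 14 | 2-[(3,5-dimethoxyphenyl)(hydroxy)methyl]-5-R1-3-(triisopropylsilyloxy)phenol | Brc1cc(OC)c2c(c1)O[C@H](c1ccc(OC)cc1)[C@H]2c1cc(O)c(C(O)c2cc(OC)cc(OC)c2)c(O[Si](C(C)C)(C(C)C)C(C)C)c1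
F11 | step 22 | hexaphenol bromide (33 with all methyl and silyl groups removed) | Brc1cc(O)c2c(c1)O[C@H](c1ccc(O)cc1)[C@H]2c1cc(O)c2c(c1)O[C@H](c1ccc(O)cc1)[C@H]2c1cc(O)cc(O)c1
F12 | step 22 | hexaacetate of F11 | Brc1cc(OC(C)=O)c2c(c1)O[C@H](c1ccc(OC(C)=O)cc1)[C@H]2c1cc(OC(C)=O)c2c(c1)O[C@H](c1ccc(OC(C)=O)cc1)[C@H]2c1cc(OC(C)=O)cc(OC(C)=O)c1
F13 | step 22 | heptaacetate of 37 | CC(=O)Oc1ccc(/C=C/c2cc(OC(C)=O)c3c(c2)O[C@H](c2ccc(OC(C)=O)cc2)[C@H]3c2cc(OC(C)=O)c3c(c2)O[C@H](c2ccc(OC(C)=O)cc2)[C@H]3c2cc(OC(C)=O)cc(OC(C)=O)c2)cc1
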